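**Retrosynthetic overview**
- The naphthazarin is unmasked last. Peri-O-demethylation is preceded by oxidative demethylation of a tetramethoxynaphthalene that already carries the complete (R)-ester side chain.
- Key disconnection: the tertiary C1'–O bond of the ester. It leads back to the achiral 2-(4,4-dimethylcyclobutenyl)tetramethoxynaphthalene and angelic acid. A catalytic enantioselective Markovnikov hydroacyloxylation sets the only stereocentre and brings in the Z-ester without any acyl transfer.
- The aryl–cyclobutene bond leads back to ortho-lithiated 1,4,5,8-tetramethoxynaphthalene and 2,2-dimethylcyclobutanone (addition and elimination in one flask).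
- Ring order: no carbocycle is built, because the naphthalene and the cyclobutane are both bought. The quinone ring is revealed in step 3 and the dihydroxy ring in step 4.

Assumption: 1,4,5,8-tetramethoxynaphthalene, 2,2-dimethylcyclobutanone and angelic acid are taken as catalogue chemicals, and the two rapidly interconverting naphthazarin tautomers are treated as one substance, drawn as in the target SMILES.

**Step 1**
Reactants: 1 1,4,5,8-tetramethoxynaphthalene; 2 2,2-dimethylcyclobutan-1-one
Product: 6 2-(4,4-dimethylcyclobut-1-en-1-yl)-1,4,5,8-tetramethoxynaphthalene, via aryllithium 3 (not isolated), via lithium alkoxide 4 (not isolated), via tertiary mesylate 5 (not isolated)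
Conditions: s-BuLi, TMEDA, THF, −78 to −40 °C; 2, −78 °C; then MsCl, Et3N, −78 °C to rt
Reagents that add atoms: none
Why: Directed ortho-metalation gives a single aryllithium because all four ring C–H are equivalent and each is ortho to OMe, 1,2-addition to the strained and therefore very electrophilic cyclobutanone follows, and sulfene-type mesylation of the alkoxide with amine-induced loss of mesylate can only take a hydrogen from the ring CH2 because the other neighbour is quaternary; no stereocentre survives this step.

**Step 2**
Reactants: 6 2-(4,4-dimethylcyclobut-1-en-1-yl)-1,4,5,8-tetramethoxynaphthalene; 7 angelic acid, (Z)-2-methylbut-2-enoic acid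
Product: 8 (1R)-2,2-dimethyl-1-(1,4,5,8-tetramethoxynaphthalen-2-yl)cyclobutyl (Z)-2-methylbut-2-enoate
Conditions: 7 (3 equiv), the appropriate enantiomer of IDPi (BINOL-derived imidodiphosphorimidate, 3,3'-(3,5-(CF3)2C6H3), N-Tf core, 5 mol %), PhMe, −40 °C, 48 h; Et3N quench at −40 °C; Et3N-deactivated silica
Reagents that add atoms: none
Why: Proposed new method: catalytic enantioselective intermolecular Markovnikov hydroacyloxylation of a strained trisubstituted aryl alkene, in which the confined chiral acid and angelic acid form a hydrogen-bonded heterodimer that protonates the olefinic CH while the carbonyl oxygen of the bound acid attacks C1 in a pre-associated, concerted-asynchronous AdE3 event, so that the C1–O bond and the (R) centre form inside the chiral pocket (CMe2 against CH2 and the OMe edge against the H edge of the aryl group give two strong steric handles) without a free cation that could ring-contract; relief of the extra cyclobutene strain makes the addition exergonic, the 1-OMe group is twisted out of conjugation by the peri 8-OMe, and together these make re-ionisation of 8 slower than its formation at −40 °C, while the absence of base and nucleophilic catalyst protects the Z-alkene; the closest known reaction types are confined-acid intramolecular hydroalkoxylation and hydrolactonisation of olefins, phosphoric acid/carboxylic acid heterodimer opening of epoxides, and racemic TfOH-catalysed hydroacyloxylation; which catalyst antipode gives (R) must be found by experiment, and both antipodes are available.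

**Step 3**
Reactants: 8 (1R)-2,2-dimethyl-1-(1,4,5,8-tetramethoxynaphthalen-2-yl)cyclobutyl (Z)-2-methylbut-2-enoate
Product: 9 6-[(1R)-1-angeloyloxy-2,2-dimethylcyclobutyl]-5,8-dimethoxy-1,4-naphthoquinone
Conditions: 8 in MeCN added to CAN (2.5 equiv) in MeCN/H2O, 0 °C, 10 min
Reagents that add atoms: water, O
Why: Ceric ammonium nitrate oxidative demethylation of a hydroquinone dimethyl ether (two one-electron oxidations, with water attacking the OMe-bearing carbons and supplying the quinone oxygens) takes the unhindered unsubstituted ring, outruns acid solvolysis of the ester under inverse addition, cannot start a Ce(IV) cyclobutanol ring opening because the oxygen is acylated, and leaves C1' and the Z-alkene untouched; any regioisomeric quinone would give the same naphthazarin in step 4.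

**Step 4**
Reactants: 9 6-[(1R)-1-angeloyloxy-2,2-dimethylcyclobutyl]-5,8-dimethoxy-1,4-naphthoquinone
Product: 12 (1R)-1-(5,8-dihydroxy-1,4-dioxo-1,4-dihydronaphthalen-2-yl)-2,2-dimethylcyclobutyl (Z)-2-methylbut-2-enoate, via bis(dichloroboryl) ether 10 (not isolated), via 6-substituted tautomer 11 (not isolated)
Conditions: BCl3 (3 equiv), CH2Cl2, −78 to −30 °C; then H2O, 0 °C
Reagents that add atoms: none
Why: In this chelation-controlled Lewis acid ether cleavage BCl3 binds each quinone carbonyl/peri-methoxy pair and chloride removes the methyl group at low temperature, while the tertiary ester now sits on an acyl-deactivated ring and does not ionise; hydrolysis gives 11, which is the fast prototropic tautomer of 12, and the stereocentre is not touched.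

**Compound list**
1 | 1,4,5,8-tetramethoxynaphthalene | COc1ccc(OC)c2c(OC)ccc(OC)c12 | starting material
2 | 2,2-dimethylcyclobutan-1-one | CC1(C)CCC1=O | starting material
3 | 2-lithio-1,4,5,8-tetramethoxynaphthalene | [Li]c1cc(OC)c2c(OC)ccc(OC)c2c1OC | intermediate
4 | lithium 2,2-dimethyl-1-(1,4,5,8-tetramethoxynaphthalen-2-yl)cyclobutan-1-olate (racemic) | [Li+].[O-]C1(CCC1(C)C)c1cc(OC)c2c(OC)ccc(OC)c2c1OC | intermediate
5 | 2,2-dimethyl-1-(1,4,5,8-tetramethoxynaphthalen-2-yl)cyclobutyl methanesulfonate (racemic) | CS(=O)(=O)OC1(CCC1(C)C)c1cc(OC)c2c(OC)ccc(OC)c2c1OC | intermediate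
6 | 2-(4,4-dimethylcyclobut-1-en-1-yl)-1,4,5,8-tetramethoxynaphthalene | CC1(C)CC=C1c1cc(OC)c2c(OC)ccc(OC)c2c1OC | intermediate
7 | angelic acid, (Z)-2-methylbut-2-enoic acid | C/C=C(/C)C(=O)O | starting material
8 | (1R)-2,2-dimethyl-1-(1,4,5,8-tetramethoxynaphthalen-2-yl)cyclobutyl (Z)-2-methylbut-2-enoate | C/C=C(/C)C(=O)O[C@]1(c2cc(OC)c3c(OC)ccc(OC)c3c2OC)CCC1(C)C | intermediate
9 | 6-[(1R)-1-angeloyloxy-2,2-dimethylcyclobutyl]-5,8-dimethoxy-1,4-naphthoquinone | C/C=C(/C)C(=O)O[C@]1(c2cc(OC)c3C(=O)C=CC(=O)c3c2OC)CCC1(C)C | intermediate
10 | 6-[(1R)-1-angeloyloxy-2,2-dimethylcyclobutyl]-5,8-bis(dichloroboryloxy)-1,4-naphthoquinone | C/C=C(/C)C(=O)O[C@]1(c2cc(OB(Cl)Cl)c3C(=O)C=CC(=O)c3c2OB(Cl)Cl)CCC1(C)C | intermediate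
11 | 6-[(1R)-1-angeloyloxy-2,2-dimethylcyclobutyl]-5,8-dihydroxy-1,4-naphthoquinone (tautomer of 12) | C/C=C(/C)C(=O)O[C@]1(c2cc(O)c3C(=O)C=CC(=O)c3c2O)CCC1(C)C | intermediate
12 | (1R)-1-(5,8-dihydroxy-1,4-dioxo-1,4-dihydronaphthalen-2-yl)-2,2-dimethylcyclobutyl (Z)-2-methylbut-2-enoate (CNP0326301.1) | C/C=C(/C)C(=O)O[C@]1(C2=CC(=O)c3c(O)ccc(O)c3C2=O)CCC1(C)C | target

Total step count: 4. Longest linear sequence: 4 (1 → 6 → 8 → 9 → 12).

**Steps most likely to fail**

Risk 1, step 2 (the proposed new reaction).
- The ee may erode through acid re-ionisation of 8.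
- The cationic manifold may leak into cyclopropylcarbinyl or homoallyl esters.
- The hindered C1 may simply not be captured.

The fallback uses known chemistry and sets out from 7 and from the lithium alkoxide 4 (step 1 run without MsCl). Acid 7 is dehydrated with DCC in CH2Cl2 to angelic anhydride F1. Alkoxide 4 is acylated in the flask with F1 in THF, −78 °C to rt. This is alkoxide/anhydride acylation, the standard non-isomerising way to make angelates, and it gives the racemic ester F2. Preparative chiral SFC then separates 8 from the (S)-ester F3, which is discarded. The route is rejoined at 8.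

Risk 2, step 4.
- BCl3 may ionise the tertiary ester.
- Chloride may isomerise the angelate to the tiglate.

The fallback sets out from 9 and replaces Lewis acid cleavage by a redox sequence. Argentic oxide in 6 M HNO3/acetone at rt for a few minutes oxidatively demethylates the remaining dimethoxy ring to the naphthalene-1,4,5,8-tetraone F4. This is reduced by two electrons in the work-up with aqueous ascorbic acid, without passing through the leuco form that would expel the ester. The route is rejoined at 12.

Risk 3, step 1.
- The metalation may be incomplete.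
- The mesylate may partly ring-contract on ionisation, giving an isopropenylcyclopropane isomer.

The fallback sets out from 2 and 3 and avoids any cationic stage. Ketone 2 is converted with LDA and PhNTf2 (THF, −78 °C) into 4,4-dimethylcyclobut-1-en-1-yl triflate F5. Aryllithium 3 is transmetalated with ZnCl2 to the arylzinc chloride F6. Negishi coupling of F5 with F6 (Pd(OAc)2/SPhos, THF, rt) gives the cyclobutene. The route is rejoined at 6.

**Further compounds**
F1 | step 2 | angelic anhydride, (Z)-2-methylbut-2-enoic anhydride | C/C=C(/C)C(=O)OC(=O)/C(C)=C\C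
F2 | step 2 | racemic 2,2-dimethyl-1-(1,4,5,8-tetramethoxynaphthalen-2-yl)cyclobutyl (Z)-2-methylbut-2-enoate | C/C=C(/C)C(=O)OC1(CCC1(C)C)c1cc(OC)c2c(OC)ccc(OC)c2c1OC
F3 | step 2 | (1S)-2,2-dimethyl-1-(1,4,5,8-tetramethoxynaphthalen-2-yl)cyclobutyl (Z)-2-methylbut-2-enoate | C/C=C(/C)C(=O)O[C@@]1(c2cc(OC)c3c(OC)ccc(OC)c3c2OC)CCC1(C)C
F4 | step 4 | (1R)-2,2-dimethyl-1-(1,4,5,8-tetraoxo-1,4,5,8-tetrahydronaphthalen-2-yl)cyclobutyl (Z)-2-methylbut-2-enoate | C/C=C(/C)C(=O)O[C@]1(C2=CC(=O)C3=C(C2=O)C(=O)C=CC3=O)CCC1(C)C
F5 | step 1 | 4,4-dimethylcyclobut-1-en-1-yl trifluoromethanesulfonate | CC1(C)CC=C1OS(=O)(=O)C(F)(F)F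
F6 | step 1 | (1,4,5,8-tetramethoxynaphthalen-2-yl)zinc chloride | Cl[Zn]c1cc(OC)c2c(OC)ccc(OC)c2c1OC
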